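**Assumption:** the target SMILES has no stereocentres and no stereogenic double bonds, so the compound is achiral and "single enantiomer" does not apply; the route only has to deliver the correct constitution.

## Retrosynthetic overview

1. Target ⇒ O‑methylation of the C5 lactam of ylidene‑diketopiperazine **9** plus a prototropic shift; **9** is already at the target's oxidation level, so no redox step is needed.
2. **9** ⇒ N1–C2 ring closure by intramolecular N‑acylation of an oxime (the oxime supplies the N–OH) in oxime‑amide ester **8**; the N4–C5 amide comes from oxime acid **6** + alanine methyl ester.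
3. **6** ⇒ indole C3–CH2 bond by nitrosoalkene alkylation of 7‑prenylindole **3** with ethyl bromopyruvate oxime **4**.
4. **3** ⇒ 7‑bromoindole + prenylzinc bromide (Negishi).
5. Ring order: the indole is purchased; the pyrazinone ring is closed in step 5 and aromatised in step 6.

## Route

**Step 1**
Reactants: **1** 7‑bromo‑1H‑indole; **2** prenyl bromide (converted in situ to prenylzinc bromide)
Product: **3** 7‑(3‑methylbut‑2‑en‑1‑yl)‑1H‑indole
Conditions: **2**, Zn dust, LiCl, THF, 0 °C (gives prenylZnBr, 2.5 equiv); then **1**, Pd(OAc)2 (2 mol %), CPhos‑type biaryl dialkylphosphine (4 mol %), THF, rt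
Reagents that add atoms: prenylzinc bromide, CC(C)=CC[Zn]Br (from prenyl bromide, CC(C)=CCBr)
Why: Negishi cross‑coupling; a bulky biarylphosphine gives the linear (α) prenyl arene, and excess organozinc tolerates the free indole N–H.

**Step 2**
Reactants: **3**; **4** ethyl 3‑bromo‑2‑(hydroxyimino)propanoate
Product: **5** ethyl (2E)‑2‑(hydroxyimino)‑3‑[7‑(3‑methylbut‑2‑enyl)‑1H‑indol‑3‑yl]propanoate
Conditions: **4** (1.2 equiv, slow addition), Na2CO3, CH2Cl2, rt
Reagents that add atoms: **4**, CCOC(=O)C(CBr)=NO
Why: base eliminates HBr from **4** to a nitrosoalkene, which the indole C3 attacks (Gilchrist–Ottenheijm conjugate addition); indole is far more nucleophilic than the prenyl alkene.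

**Step 3**
Reactants: **5**
Product: **6** (2E)‑2‑(hydroxyimino)‑3‑[7‑(3‑methylbut‑2‑enyl)‑1H‑indol‑3‑yl]propanoic acid
Conditions: LiOH·H2O, THF/H2O, 0 °C → rt; then citric acid to pH 3 at 0 °C
Reagents that add atoms: hydroxide/water, [OH-] (O)
Why: simple saponification; the oxime, indole and prenyl group are base‑stable, and cold mild acidification avoids decarboxylation.

**Step 4**
Reactants: **6**; **7** methyl L‑alaninate hydrochloride (the DL ester works equally)
Product: **8** methyl N‑{(2E)‑2‑(hydroxyimino)‑3‑[7‑(3‑methylbut‑2‑enyl)‑1H‑indol‑3‑yl]propanoyl}‑L‑alaninate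
Conditions: EDC·HCl, N‑hydroxysuccinimide, DMF, 0 °C; then **7**, N‑methylmorpholine, 0 °C → rt
Reagents that add atoms: **7**, C[C@H](N)C(=O)OC.Cl
Why: carbodiimide/active‑ester amidation; the amine outcompetes the weakly nucleophilic oxime OH, as in syntheses of α‑oximino‑amide natural products.

**Step 5**
Reactants: **8**
Product: **9** (6Z)‑1‑hydroxy‑3‑methyl‑6‑{[7‑(3‑methylbut‑2‑enyl)‑1H‑indol‑3‑yl]methylidene}piperazine‑2,5‑dione (tautomer of the 1,5‑dihydroxypyrazinone; C3 configuration and alkene geometry are irrelevant)
Conditions: NaOMe (2 equiv), MeOH, Ar, rt → 50 °C; AcOH quench; use promptly (air‑sensitive)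
Reagents that add atoms: none (MeOH is lost)
Why: intramolecular N‑acylation of the oxime by the ester (6‑membered cyclocondensation, as in 1‑hydroxy‑2‑pyridone syntheses from δ‑keto esters and hydroxylamine). The (E)‑oxime lone pair points at the ester, the 7‑membered O‑acyl product is reversible under methoxide, and the N‑acyl nitrone tautomerises to the stable ene‑hydroxamate anion.

**Step 6**
Reactants: **9**
Product: **10** astepyrazinoxide, 1‑hydroxy‑5‑methoxy‑3‑methyl‑6‑{[7‑(3‑methylbut‑2‑enyl)‑1H‑indol‑3‑yl]methyl}pyrazin‑2(1H)‑one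
Conditions: Me3OBF4 (1.1 equiv), CH2Cl2, 0 °C → rt, no base; then MeOH quench, Et3N, rt
Reagents that add atoms: trimethyloxonium tetrafluoroborate, C[O+](C)C.F[B-](F)(F)F (adds CH3)
Why: Meerwein lactim‑ether formation on the most basic carbonyl (the C5 lactam, vinylogously donated by the indole), while the un‑ionised N–OH is inert without base. Et3N then moves the C3–H to the exocyclic carbon, giving the aromatic pyrazinone and erasing the only stereocentre.

## Compound list

1 | 7‑bromo‑1H‑indole | Brc1cccc2cc[nH]c12 | starting material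
2 | prenyl bromide (1‑bromo‑3‑methylbut‑2‑ene) | CC(C)=CCBr | starting material
3 | 7‑(3‑methylbut‑2‑en‑1‑yl)‑1H‑indole | CC(C)=CCc1cccc2cc[nH]c12 | intermediate
4 | ethyl 3‑bromo‑2‑(hydroxyimino)propanoate | CCOC(=O)C(CBr)=NO | starting material
5 | ethyl (2E)‑2‑(hydroxyimino)‑3‑(7‑prenyl‑1H‑indol‑3‑yl)propanoate | CCOC(=O)/C(Cc1c[nH]c2c(CC=C(C)C)cccc12)=N/O | intermediate
6 | (2E)‑2‑(hydroxyimino)‑3‑(7‑prenyl‑1H‑indol‑3‑yl)propanoic acid | OC(=O)/C(Cc1c[nH]c2c(CC=C(C)C)cccc12)=N/O | intermediate
7 | methyl L‑alaninate hydrochloride | C[C@H](N)C(=O)OC.Cl | starting material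
8 | methyl N‑[(2E)‑2‑(hydroxyimino)‑3‑(7‑prenyl‑1H‑indol‑3‑yl)propanoyl]‑L‑alaninate | COC(=O)[C@H](C)NC(=O)/C(Cc1c[nH]c2c(CC=C(C)C)cccc12)=N/O | intermediate
9 | (6Z)‑1‑hydroxy‑3‑methyl‑6‑[(7‑prenyl‑1H‑indol‑3‑yl)methylidene]piperazine‑2,5‑dione (C3 unspecified) | CC1NC(=O)/C(=C/c2c[nH]c3c(CC=C(C)C)cccc23)N(O)C1=O | intermediate
10 | astepyrazinoxide (achiral) | COc1nc(C)c(=O)n(O)c1Cc1c[nH]c2c(CC=C(C)C)cccc12 | target

## Summary

Total steps: 6. Longest linear sequence: 6 (fully linear from 7‑bromoindole).

Steps most likely to fail, each with a fallback that changes the approach: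

1. **Step 5 (oxime N‑acylation ring closure).** It may be slow, or divert to O‑acylation or Beckmann‑type fragmentation. Fallback: close the ring at N1–C6 instead. Deoximate to the indolylpyruvoyl amide (aq. TiCl3), carry the alanine C‑terminus as an O‑allyl hydroxamate, and let the hydroxamate N–H add to the α‑keto amide and dehydrate (TsOH). Then O‑methylate and remove the allyl group with Pd(0).
2. **Step 6 (chemoselective O5‑methylation with free N–OH).** N–O or N4 methylation could compete. Fallback: protect the hydroxamic acid first as its O‑allyl ether (allyl bromide, K2CO3), form the lactim ether and aromatise, then deallylate with Pd(PPh3)4/morpholine, which leaves the prenyl group and indole untouched.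
3. **Step 4 (coupling of the free α‑oximino acid).** Activation could cause decarboxylative fragmentation to the nitrile or O‑acylation. Fallback: reverse the bond order. Make N‑(3‑bromo‑2‑hydroxyiminopropanoyl)‑Ala‑OMe from bromopyruvoyl chloride and **7**, then NH2OH, and use it as the nitrosoalkene precursor with **3**; this gives **8** directly and avoids acid **6**.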